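**Plan**
- Retrosynthesis: the O–Si bonds are cut last. Ring A is then opened at C5–C6, C7–C8 and C4a–C5, which returns a ketene (C5, C8, from an acid chloride) and (triisopropylsilyloxy)acetylene (C6, C7).
- Enabling feature: ring A is a phloroglucinol whose C4a=C8a bond is the enol-ether double bond of a ready-made 2-aryloxy-4-pyranone (ring C). That bond plays the part of the vinyl group of a vinylketene.
- The acid chloride is cut at C8–C5 (CO2) and at C8–CH2 (prenyl bromide), both lateral bonds of a 6-methyl-4-pyranone. Ring C is cut at O1–C2 and C3–C4 into acetylketene and an aryl ethynyl ether made from hydroquinone.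
- Forward order: ring B (hydroquinone), aryl ethynyl ether, ring C by [4+2], prenylation, carboxylation, acid chloride, ring A by benzannulation, desilylation.
- Stereochemistry: the target has no stereocentre and no stereogenic double bond. The racemic centre of the acid and of the ring-closure intermediates disappears on aromatization.

Key step: step 9

Remark: all three phenol oxygens are carried as triisopropylsilyl ethers, so that one buffered fluoride step ends the synthesis and no acid meets the 7-hydroxy-8-prenyl unit. The siloxyalkyne is assumed not to be purchasable and is made in step 8.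

Step 1
Reactants: 1 hydroquinone
Product: 2 4-[(triisopropylsilyl)oxy]phenol
Conditions: i-Pr3SiCl, imidazole, DMF, 0 °C to rt (1 in threefold excess)
Reagents that add atoms: chlorotriisopropylsilane, CC(C)[Si](Cl)(C(C)C)C(C)C
Why: Silyl ether formation on a phenol; the excess of the diol keeps bis-silylation low and unreacted hydroquinone is washed out with water.

Step 2
Reactants: 2 4-[(triisopropylsilyl)oxy]phenol; 3 trichloroethylene
Product: 5 1-{[(E)-1,2-dichloroethenyl]oxy}-4-[(triisopropylsilyl)oxy]benzene, via dichloroacetylene 4 (not isolated)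
Conditions: KH, THF, 0 °C; then Cl2C=CHCl, 0 °C to rt
Reagents that add atoms: none
Why: Elimination–addition: base strips HCl from 3 to give 4, and the phenoxide adds anti across it and is protonated, which should give the E-dichlorovinyl ether without touching the bulky aryl silyl ether.

Step 3
Reactants: 5 1-{[(E)-1,2-dichloroethenyl]oxy}-4-[(triisopropylsilyl)oxy]benzene
Product: 8 1-(ethynyloxy)-4-[(triisopropylsilyl)oxy]benzene, via chloroethynyl ether 6 (not isolated), via lithium acetylide 7 (not isolated)
Conditions: n-BuLi (2.3 equiv), THF, −78 to −40 °C; then H2O, −78 °C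
Reagents that add atoms: none
Why: Dehydrochlorination to 6 followed by chlorine–lithium exchange (the usual dichlorovinyl ether route to alkynyl ethers) gives 7, which water protonates; an aryl triisopropylsilyl ether is inert to n-BuLi at this temperature.

Step 4
Reactants: 8 1-(ethynyloxy)-4-[(triisopropylsilyl)oxy]benzene; 9 2,2,6-trimethyl-4H-1,3-dioxin-4-one
Product: 11 6-methyl-2-{4-[(triisopropylsilyl)oxy]phenoxy}-4H-pyran-4-one, via acetylketene 10 (not isolated)
Conditions: PhMe, 110 °C, slow addition of 9 to 8 (1.5 equiv), acetone distilled off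
Reagents that add atoms: none
Why: Retro-[4+2] of the dioxinone releases 10, an electron-poor 1-oxadiene that should add to the electron-rich alkyne in an inverse-demand hetero-Diels–Alder reaction, the terminal alkyne carbon bonding to the ketene carbon (C3–C4) and the acetyl oxygen to the oxygen-bearing carbon (O1–C2), so that the pyranone forms directly at the aromatic oxidation level.

Step 5
Reactants: 11 6-methyl-2-{4-[(triisopropylsilyl)oxy]phenoxy}-4H-pyran-4-one; 12 prenyl bromide
Product: 14 2-(4-methylpent-3-en-1-yl)-6-{4-[(triisopropylsilyl)oxy]phenoxy}-4H-pyran-4-one, via lithium dienolate 13 (not isolated)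
Conditions: LiN(SiMe3)2 (1.0 equiv), THF, −78 °C; then 12, −78 to −20 °C
Reagents that add atoms: none
Why: Lateral (vinylogous) deprotonation of the 6-methyl group of a 4-pyranone gives 13, which the allylic bromide alkylates at the exocyclic carbon by SN2 substitution; one equivalent of base limits dialkylation.

Step 6
Reactants: 14 2-(4-methylpent-3-en-1-yl)-6-{4-[(triisopropylsilyl)oxy]phenoxy}-4H-pyran-4-one
Product: 16 rac-5-methyl-2-(4-oxo-6-{4-[(triisopropylsilyl)oxy]phenoxy}-4H-pyran-2-yl)hex-4-enoic acid, via lithium dienolate 15 (not isolated)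
Conditions: LiN(SiMe3)2, THF, −78 °C; CO2 (g), −78 to −20 °C; then cold dilute HCl to pH 3
Reagents that add atoms: carbon dioxide, O=C=O
Why: A second lateral lithiation at the only acidic carbon and carboxylation of 15 install the future C5; cold acidification and immediate use guard against decarboxylation of this vinylogous β-keto acid.

Step 7
Reactants: 16 rac-5-methyl-2-(4-oxo-6-{4-[(triisopropylsilyl)oxy]phenoxy}-4H-pyran-2-yl)hex-4-enoic acid
Product: 17 rac-5-methyl-2-(4-oxo-6-{4-[(triisopropylsilyl)oxy]phenoxy}-4H-pyran-2-yl)hex-4-enoyl chloride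
Conditions: 1-chloro-N,N,2-trimethylprop-1-en-1-amine, CH2Cl2, 0 °C to rt; solvent removed, used crude
Reagents that add atoms: 1-chloro-N,N,2-trimethylprop-1-en-1-amine, CC(C)=C(Cl)N(C)C
Why: Acid chloride formation with an α-chloroenamine runs under neutral conditions without free HCl, which spares the trisubstituted alkene, the aryl silyl ether and the aryloxypyranone.

Step 8
Reactants: 18 acetylene; 19 triisopropylsilyl trifluoromethanesulfonate
Product: 22 (ethynyloxy)tri(propan-2-yl)silane [(triisopropylsilyloxy)acetylene], via lithium acetylide 20 (not isolated), via lithium ethynolate 21 (not isolated)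
Conditions: HC≡CH (excess), n-BuLi, THF, −78 °C; t-BuOOLi (from t-BuOOH and LiN(SiMe3)2), −78 to −20 °C; then 19, −78 to 0 °C; distillation
Reagents that add atoms: tert-butyl hydroperoxide, CC(C)(C)OO
Why: Electrophilic hydroxylation of a lithium acetylide with lithium tert-butyl peroxide gives ynolate 21, and the hard, bulky silyl triflate silylates it on oxygen (the standard route to 1-siloxyalkynes, applied here to acetylene itself); the triisopropylsilyl group is chosen because it slows the 1,3-shift to the silylketene.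

Step 9
Reactants: 17 rac-5-methyl-2-(4-oxo-6-{4-[(triisopropylsilyl)oxy]phenoxy}-4H-pyran-2-yl)hex-4-enoyl chloride; 22 (ethynyloxy)tri(propan-2-yl)silane
Product: 27 5-hydroxy-8-(3-methylbut-2-en-1-yl)-7-[(triisopropylsilyl)oxy]-2-{4-[(triisopropylsilyl)oxy]phenoxy}-4H-chromen-4-one, via ketene 23 (not isolated), via cyclobutenone 24 (not isolated), via dienylketene 25 (not isolated), via dienone 26 (not isolated)
Conditions: Et3N, 22 (2 equiv), PhMe, 0 °C to rt; then 90 °C
Reagents that add atoms: none
Why: Et3N removes the doubly activated α-hydrogen of 17 (dehydrochlorination) to give ketene 23, and the [2+2] cycloaddition with ynol silyl ether 22 joins the electrophilic ketene carbonyl carbon to the unsubstituted, nucleophilic alkyne carbon (C5–C6) and the ketene α-carbon to the oxygen-bearing alkyne carbon (C7–C8), giving 3-silyloxycyclobutenone 24. On heating, 24 opens by reversible conrotatory 4π electrocyclic cleavage of the former ketene C–C bond to dienylketene 25, and ring A closes by disrotatory 6π electrocyclization of the ketene carbon onto the nucleophilic pyranone carbon next to the ring carbonyl (C4a–C5, six-membered carbocycle annulated to ring C) to give dienone 26. Enolization of 26, a cyclic β-diketone, makes ring A aromatic and leaves the 5-hydroxyl chelated to the C4 carbonyl in 27. The closest known reaction type is the Danheiser benzannulation of aryl- and vinylketenes with alkoxy- or siloxyalkynes, including the variant in which the ketene comes from an acid chloride and a tertiary amine. No stereocentre is created that persists, since the racemic centres of 24 and 26 vanish on ring opening and aromatization. The regiochemistry needed (7-silyloxy, 5-hydroxy, 8-prenyl) is secured by the ynol ether polarity in the cycloaddition and by the prenyl group and C8a already sitting on the ketene α-carbon, the only cyclization-competent geometry of 25 is reached through the reversible ring opening, and excess 22 limits ketene dimerization and O-acylation of 27.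

Step 10
Reactants: 27 5-hydroxy-8-(3-methylbut-2-en-1-yl)-7-[(triisopropylsilyl)oxy]-2-{4-[(triisopropylsilyl)oxy]phenoxy}-4H-chromen-4-one
Product: 28 Epimedonin G [5,7-dihydroxy-2-(4-hydroxyphenoxy)-8-(3-methylbut-2-en-1-yl)-4H-chromen-4-one]
Conditions: Bu4NF, AcOH, THF, 0 °C to rt
Reagents that add atoms: none
Why: Fluoride-induced cleavage of both aryl silyl ethers (desilylation), buffered with AcOH so that the phenoxides are protonated at once and neither the base-sensitive 2-aryloxychromone nor the acid-sensitive prenyl group is put at risk.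

**Compound list**
1 | hydroquinone | Oc1ccc(O)cc1 | starting material
2 | 4-[(triisopropylsilyl)oxy]phenol | CC(C)[Si](Oc1ccc(O)cc1)(C(C)C)C(C)C | intermediate
3 | trichloroethylene | ClC=C(Cl)Cl | starting material
4 | dichloroacetylene | ClC#CCl | intermediate (not isolated)
5 | 1-{[(E)-1,2-dichloroethenyl]oxy}-4-[(triisopropylsilyl)oxy]benzene | Cl/C=C(/Cl)Oc1ccc(O[Si](C(C)C)(C(C)C)C(C)C)cc1 | intermediate
6 | 1-[(chloroethynyl)oxy]-4-[(triisopropylsilyl)oxy]benzene | ClC#COc1ccc(O[Si](C(C)C)(C(C)C)C(C)C)cc1 | intermediate (not isolated)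
7 | lithium {4-[(triisopropylsilyl)oxy]phenoxy}acetylide | [Li]C#COc1ccc(O[Si](C(C)C)(C(C)C)C(C)C)cc1 | intermediate (not isolated)
8 | 1-(ethynyloxy)-4-[(triisopropylsilyl)oxy]benzene | C#COc1ccc(O[Si](C(C)C)(C(C)C)C(C)C)cc1 | intermediate
9 | 2,2,6-trimethyl-4H-1,3-dioxin-4-one | CC1=CC(=O)OC(C)(C)O1 | starting material
10 | acetylketene (but-1-ene-1,3-dione) | CC(=O)C=C=O | intermediate (not isolated)
11 | 6-methyl-2-{4-[(triisopropylsilyl)oxy]phenoxy}-4H-pyran-4-one | Cc1cc(=O)cc(Oc2ccc(O[Si](C(C)C)(C(C)C)C(C)C)cc2)o1 | intermediate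
12 | prenyl bromide (1-bromo-3-methylbut-2-ene) | CC(C)=CCBr | starting material
13 | lithium 2-methylidene-6-{4-[(triisopropylsilyl)oxy]phenoxy}-2H-pyran-4-olate | C=C1C=C(O[Li])C=C(Oc2ccc(O[Si](C(C)C)(C(C)C)C(C)C)cc2)O1 | intermediate (not isolated)
14 | 2-(4-methylpent-3-en-1-yl)-6-{4-[(triisopropylsilyl)oxy]phenoxy}-4H-pyran-4-one | CC(C)=CCCc1cc(=O)cc(Oc2ccc(O[Si](C(C)C)(C(C)C)C(C)C)cc2)o1 | intermediate
15 | lithium 2-(4-methylpent-3-en-1-ylidene)-6-{4-[(triisopropylsilyl)oxy]phenoxy}-2H-pyran-4-olate | CC(C)=CCC=C1C=C(O[Li])C=C(Oc2ccc(O[Si](C(C)C)(C(C)C)C(C)C)cc2)O1 | intermediate (not isolated)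
16 | rac-5-methyl-2-(4-oxo-6-{4-[(triisopropylsilyl)oxy]phenoxy}-4H-pyran-2-yl)hex-4-enoic acid | CC(C)=CCC(C(=O)O)c1cc(=O)cc(Oc2ccc(O[Si](C(C)C)(C(C)C)C(C)C)cc2)o1 | intermediate
17 | rac-5-methyl-2-(4-oxo-6-{4-[(triisopropylsilyl)oxy]phenoxy}-4H-pyran-2-yl)hex-4-enoyl chloride | CC(C)=CCC(C(Cl)=O)c1cc(=O)cc(Oc2ccc(O[Si](C(C)C)(C(C)C)C(C)C)cc2)o1 | intermediate
18 | acetylene | C#C | starting material
19 | triisopropylsilyl trifluoromethanesulfonate | CC(C)[Si](OS(=O)(=O)C(F)(F)F)(C(C)C)C(C)C | starting material
20 | lithium acetylide | [Li]C#C | intermediate (not isolated)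
21 | lithium ethynolate | [Li]OC#C | intermediate (not isolated)
22 | (ethynyloxy)tri(propan-2-yl)silane | C#CO[Si](C(C)C)(C(C)C)C(C)C | intermediate
23 | 5-methyl-2-(4-oxo-6-{4-[(triisopropylsilyl)oxy]phenoxy}-4H-pyran-2-yl)hexa-1,4-dien-1-one | CC(C)=CCC(=C=O)c1cc(=O)cc(Oc2ccc(O[Si](C(C)C)(C(C)C)C(C)C)cc2)o1 | intermediate (not isolated)
24 | rac-4-(3-methylbut-2-en-1-yl)-4-(4-oxo-6-{4-[(triisopropylsilyl)oxy]phenoxy}-4H-pyran-2-yl)-3-[(triisopropylsilyl)oxy]cyclobut-2-en-1-one | CC(C)=CCC1(C(=O)C=C1O[Si](C(C)C)(C(C)C)C(C)C)c1cc(=O)cc(Oc2ccc(O[Si](C(C)C)(C(C)C)C(C)C)cc2)o1 | intermediate (not isolated)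
25 | (3E)-7-methyl-4-(4-oxo-6-{4-[(triisopropylsilyl)oxy]phenoxy}-4H-pyran-2-yl)-3-[(triisopropylsilyl)oxy]octa-1,3,6-trien-1-one | O=C=C/C(O[Si](C(C)C)(C(C)C)C(C)C)=C(/CC=C(C)C)c1cc(=O)cc(Oc2ccc(O[Si](C(C)C)(C(C)C)C(C)C)cc2)o1 | intermediate (not isolated)
26 | rac-8-(3-methylbut-2-en-1-yl)-7-[(triisopropylsilyl)oxy]-2-{4-[(triisopropylsilyl)oxy]phenoxy}-4aH-chromene-4,5-dione | CC(C)=CCC1=C2OC(Oc3ccc(O[Si](C(C)C)(C(C)C)C(C)C)cc3)=CC(=O)C2C(=O)C=C1O[Si](C(C)C)(C(C)C)C(C)C | intermediate (not isolated)
27 | 5-hydroxy-8-(3-methylbut-2-en-1-yl)-7-[(triisopropylsilyl)oxy]-2-{4-[(triisopropylsilyl)oxy]phenoxy}-4H-chromen-4-one | CC(C)=CCc1c(O[Si](C(C)C)(C(C)C)C(C)C)cc(O)c2c(=O)cc(Oc3ccc(O[Si](C(C)C)(C(C)C)C(C)C)cc3)oc12 | intermediate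
28 | Epimedonin G | CC(C)=CCc1c(O)cc(O)c2c(=O)cc(Oc3ccc(O)cc3)oc12 | target

**Count**
Total steps: 10. Longest linear sequence: 9 steps (steps 1 to 7, 9 and 10); step 8 is a one-step side branch.

**Steps most likely to fail**

1. Step 9 (benzannulation). The ketene may dimerize or acylate the phenol as it forms, the siloxyalkyne may isomerize to the silylketene before it is consumed, or the cyclobutenone may decompose before the reversible ring opening funnels it to the cyclization-competent geometry. The fallback closes ring A by C-acylation instead of alkyne cycloaddition; it sets out from acid chloride 17 and returns at target 28. Compound 17 would acylate 2,2-dimethyl-1,3-dioxane-4,6-dione (pyridine, CH2Cl2, 0 °C) to give the acyl Meldrum's acid rac-5-[1-hydroxy-5-methyl-2-(4-oxo-6-{4-[(triisopropylsilyl)oxy]phenoxy}-4H-pyran-2-yl)hex-4-en-1-ylidene]-2,2-dimethyl-1,3-dioxane-4,6-dione F1. Heating F1 in dilute toluene (100 °C) should expel acetone and CO2 and release the acylketene rac-7-methyl-4-(4-oxo-6-{4-[(triisopropylsilyl)oxy]phenoxy}-4H-pyran-2-yl)octa-1,6-diene-1,3-dione F2. The enol of F2 is a dienylketene of the same kind as 25 and should close onto the pyranone carbon in the same way, an intramolecular C-acylation like the classical ring closure of 4-arylacetoacetic esters to naphthalene-1,3-diols. This would give 5,7-dihydroxy-8-(3-methylbut-2-en-1-yl)-2-{4-[(triisopropylsilyl)oxy]phenoxy}-4H-chromen-4-one F3, and Bu4NF/AcOH as in step 10 then removes the one silyl group to give 28.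

2. Step 4 (pyranone by hetero-Diels–Alder). The aryl ethynyl ether may polymerize at the temperature the dioxinone needs for its retro-[4+2], and acetylketene may dimerize faster than it is trapped. The fallback brings the aryloxy group in by addition–elimination at C2 of a preformed pyranone; it sets out from phenol 2 and returns at pyranone 11. Purchased 4,4-bis(methylsulfanyl)but-3-en-2-one would be acetylated at its methyl group (NaH, EtOAc, THF; Claisen condensation) to 6,6-bis(methylsulfanyl)hex-5-ene-2,4-dione F4. Acid treatment (TsOH, PhH, reflux) should cyclize F4 with loss of methanethiol to 6-methyl-2-(methylsulfanyl)-4H-pyran-4-one F5, and mCPBA (CH2Cl2, 0 °C) would oxidize it to 6-methyl-2-(methylsulfonyl)-4H-pyran-4-one F6. The sodium salt of 2 (NaH, THF, 0 °C to rt) then displaces methanesulfinate from F6, the way 2-aryloxychromones are made from 2-sulfonylchromones, to give 11.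

3. Step 8 (siloxyalkyne). Monolithium acetylide may disproportionate to the insoluble dilithium compound before it is oxidized, silylation may occur partly on carbon, and the product may rearrange to the silylketene on work-up. The fallback makes the ynolate by ring fragmentation instead of acetylide oxidation; it sets out from silyl triflate 19 and returns at siloxyalkyne 22. Purchased 3-phenylisoxazole would be lithiated at C5 (n-BuLi, THF, −78 °C) to (3-phenyl-1,2-oxazol-5-yl)lithium F7, which on warming should fragment to benzonitrile and lithium ethynolate 21. Compound 19 then silylates 21 on oxygen as in step 8, and 22 is separated from benzonitrile by distillation.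

**Further compounds**
F1 | step 9 | rac-5-[1-hydroxy-5-methyl-2-(4-oxo-6-{4-[(triisopropylsilyl)oxy]phenoxy}-4H-pyran-2-yl)hex-4-en-1-ylidene]-2,2-dimethyl-1,3-dioxane-4,6-dione | CC(C)=CCC(C(O)=C1C(=O)OC(C)(C)OC1=O)c1cc(=O)cc(Oc2ccc(O[Si](C(C)C)(C(C)C)C(C)C)cc2)o1
F2 | step 9 | rac-7-methyl-4-(4-oxo-6-{4-[(triisopropylsilyl)oxy]phenoxy}-4H-pyran-2-yl)octa-1,6-diene-1,3-dione | CC(C)=CCC(C(=O)C=C=O)c1cc(=O)cc(Oc2ccc(O[Si](C(C)C)(C(C)C)C(C)C)cc2)o1
F3 | step 9 | 5,7-dihydroxy-8-(3-methylbut-2-en-1-yl)-2-{4-[(triisopropylsilyl)oxy]phenoxy}-4H-chromen-4-one | CC(C)=CCc1c(O)cc(O)c2c(=O)cc(Oc3ccc(O[Si](C(C)C)(C(C)C)C(C)C)cc3)oc12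
F4 | step 4 | 6,6-bis(methylsulfanyl)hex-5-ene-2,4-dione | CC(=O)CC(=O)C=C(SC)SC
F5 | step 4 | 6-methyl-2-(methylsulfanyl)-4H-pyran-4-one | CSc1cc(=O)cc(C)o1
F6 | step 4 | 6-methyl-2-(methylsulfonyl)-4H-pyran-4-one | CS(=O)(=O)c1cc(=O)cc(C)o1
F7 | step 8 | (3-phenyl-1,2-oxazol-5-yl)lithium | [Li]c1cc(-c2ccccc2)no1
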